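**Plan**

1. Locants (germacrane numbering): C1 enol-ether carbon, C2 ring CH=, C3 ring CH2, C4 O-bearing methyl carbon, C5 exocyclic CH=, C6/C7/C11/C12 the γ/β/α/carbonyl carbons of the butenolide, C13 the CH2OAc carbon, C8 the ester carbinol, C9 CH2, C10 the methyl carbinol.
2. Cuts, in order: C13 acetate and silyl groups; then C5=C6, the one bond shared by the nine-membered ring (O, C4, C5, C6, C7, C8, C9, C10, C1) and the butenolide π system, giving a C5 aldehyde and the C6H2 of the lactone; then C1–O (dihydrofuran, from a C1≡C2 alkyne and C4–OH), C7–C8 (bromobutenolide + aldehyde) and C2–C3 (acetylide + epoxide).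
3. Forward: a C8–C10/C1–C2 alkyne, a C3–C5 epoxide and a bromobutenolide (C6, C7, C11–C13) are joined into an open chain. The butenolide ring is present from the start, the dihydrofuran ring is closed second by gold-catalysed 5-endo hydroalkoxylation, and the nine-membered ring (and with it the ten-membered carbocycle) is closed last by an intramolecular vinylogous aldol condensation.
4. Enabling feature: C6H2 is the vinylogous α-position of the C12 carbonyl through C11=C7, so silylation turns the lactone into an aromatic 2-silyloxyfuran nucleophilic at C6, while C5 sits on the fully substituted C4 and cannot enolise. Elimination then gives C5=C6 cis inside the ring, a geometry an open-chain condensation would not deliver.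
5. Stereochemistry: C10 from Sharpless epoxidation of an enynol, C4 from (R)-2-methylglycidol, C8 from a ligand-controlled Ni/Cr addition; all three are set before the ring closures and are not touched afterwards.

Key step: step 16

Remark: (E)-3-methylpent-2-en-4-yn-1-ol, (R)-2-methylglycidol and tetronic acid are taken as purchased materials.

**Route**

Step 1
Reactants: 1 (E)-3-methylpent-2-en-4-yn-1-ol
Product: 2 [(2S,3S)-3-ethynyl-3-methyloxiran-2-yl]methanol
Conditions: Ti(OiPr)4 (cat.), L-(+)-diethyl tartrate (cat.), t-BuOOH, 4 Å MS, CH2Cl2, −20 °C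
Reagents that add atoms: tert-butyl hydroperoxide, CC(C)(C)OO
Why: Katsuki–Sharpless asymmetric epoxidation of an (E)-trisubstituted allylic alcohol; the L-(+)-tartrate complex delivers oxygen to the same face as in the geraniol case, giving the (2S,3S)-epoxide and so fixing the future C10.

Step 2
Reactants: 2 [(2S,3S)-3-ethynyl-3-methyloxiran-2-yl]methanol
Product: 3 (R)-3-methylpent-4-yne-1,3-diol
Conditions: NaAlH2(OCH2CH2OMe)2 (Red-Al), THF, 0 °C; Rochelle salt work-up
Reagents that add atoms: none
Why: Hydroxyl-directed hydride delivery from the C1 aluminate opens 2,3-epoxy alcohols at C2 (the Red-Al 1,3-diol opening); the C3–O bond is not broken, so the tertiary carbinol keeps its configuration, and the terminal alkyne is held as its aluminium acetylide, which resists hydroalumination.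

Step 3
Reactants: 3 (R)-3-methylpent-4-yne-1,3-diol
Product: 4 (R)-5-[(4-methoxybenzyl)oxy]-3-methylpent-1-yn-3-ol
Conditions: NaH (1 equiv), 4-MeOC6H4CH2Cl, Bu4NI (cat.), THF/DMF, 0 °C to rt
Reagents that add atoms: 4-methoxybenzyl chloride, COc1ccc(CCl)cc1
Why: Williamson etherification; the primary alkoxide is alkylated far faster than the hindered tertiary propargylic one.

Step 4
Reactants: 4 (R)-5-[(4-methoxybenzyl)oxy]-3-methylpent-1-yn-3-ol
Product: 5 (R)-triethyl({5-[(4-methoxybenzyl)oxy]-3-methylpent-1-yn-3-yl}oxy)silane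
Conditions: Et3SiOTf, 2,6-lutidine, CH2Cl2, −78 to 0 °C
Reagents that add atoms: triethylsilyl triflate, CC[Si](CC)(CC)OS(=O)(=O)C(F)(F)F
Why: Silyl triflate silylation is the standard way to protect a hindered tertiary alcohol, and the silyl ether keeps the propargylic oxygen from ionising in the later gold step.

Step 5
Reactants: 6 (R)-2-methylglycidol
Product: 7 triethylsilyl ether of (R)-2-methylglycidol, triethyl[(2-methyloxiran-2-yl)methoxy]silane (quaternary carbon arranged as in 6; the descriptor becomes S by priority only)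
Conditions: Et3SiCl, Et3N, DMAP (cat.), CH2Cl2, 0 °C
Reagents that add atoms: chlorotriethylsilane, CC[Si](Cl)(CC)CC
Why: Base-mediated silylation of the primary alcohol leaves the epoxide and its stereocentre untouched; a primary triethylsilyl ether is chosen because it can later be oxidised directly to the aldehyde.

Step 6
Reactants: 5 (R)-triethyl({5-[(4-methoxybenzyl)oxy]-3-methylpent-1-yn-3-yl}oxy)silane; 7 triethylsilyl ether of (R)-2-methylglycidol
Product: 9 (2S,6R)-8-[(4-methoxybenzyl)oxy]-2,6-dimethyl-1,6-bis[(triethylsilyl)oxy]oct-4-yn-2-ol, via lithium acetylide 8 (not isolated)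
Conditions: n-BuLi, THF, −78 °C; BF3·OEt2; then 7, −78 °C
Reagents that add atoms: none
Why: BF3-mediated opening of an epoxide by a lithium acetylide occurs by SN2 attack at the unsubstituted CH2 (C3), so the C2–C3 bond forms and the quaternary carbinol C4 is carried over unchanged from the glycidol.

Step 7
Reactants: 9 (2S,6R)-8-[(4-methoxybenzyl)oxy]-2,6-dimethyl-1,6-bis[(triethylsilyl)oxy]oct-4-yn-2-ol
Product: 10 (3R,7S)-3,7-dimethyl-3,8-bis[(triethylsilyl)oxy]oct-4-yne-1,7-diol
Conditions: DDQ, CH2Cl2/pH 7 buffer, 0 °C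
Reagents that add atoms: none
Why: Oxidative cleavage of the 4-methoxybenzyl ether by DDQ; it is placed here, before the electron-rich dihydrofuran exists, because that ring could lose an allylic hydride to DDQ.

Step 8
Reactants: 10 (3R,7S)-3,7-dimethyl-3,8-bis[(triethylsilyl)oxy]oct-4-yne-1,7-diol
Product: 11 (3R,7S)-7-hydroxy-3,7-dimethyl-3,8-bis[(triethylsilyl)oxy]oct-4-ynal
Conditions: Dess–Martin periodinane, NaHCO3, CH2Cl2, 0 °C to rt
Reagents that add atoms: none
Why: Dess–Martin oxidation converts the primary alcohol into the C8 aldehyde under buffered conditions, and the tertiary C4 alcohol cannot be oxidised.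

Step 9
Reactants: 12 tetronic acid (furan-2,4(3H,5H)-dione)
Product: 13 4-bromo-2-oxo-2,5-dihydrofuran-3-carbaldehyde
Conditions: POBr3, DMF, CH2Cl2, 0 °C to rt; aq. NaOAc work-up
Reagents that add atoms: N,N-dimethylformamide, CN(C)C=O; phosphorus oxybromide, O=P(Br)(Br)Br; water, O
Why: Vilsmeier–Haack haloformylation of a cyclic β-dicarbonyl compound (as with 4-hydroxycoumarin) formylates the nucleophilic C3 and turns the enol hydroxyl into the vinylogous acyl bromide, placing C13 and the C7 handle in one operation.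

Step 10
Reactants: 13 4-bromo-2-oxo-2,5-dihydrofuran-3-carbaldehyde
Product: 14 4-bromo-3-(hydroxymethyl)furan-2(5H)-one
Conditions: NaBH4, CeCl3·7H2O, MeOH/THF, −78 °C
Reagents that add atoms: none
Why: Luche reduction gives 1,2-addition of hydride to the aldehyde at low temperature, faster than attack on the lactone or addition–elimination at the β-bromide.

Step 11
Reactants: 14 4-bromo-3-(hydroxymethyl)furan-2(5H)-one
Product: 15 4-bromo-3-{[(tert-butyldimethylsilyl)oxy]methyl}furan-2(5H)-one
Conditions: t-BuMe2SiOTf, 2,6-lutidine, CH2Cl2, −78 °C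
Reagents that add atoms: tert-butyldimethylsilyl triflate, CC(C)(C)[Si](C)(C)OS(=O)(=O)C(F)(F)F
Why: Silylation with a silyl triflate and a hindered base avoids nucleophilic amines, which would displace the β-bromide by addition–elimination.

Step 12
Reactants: 11 (3R,7S)-7-hydroxy-3,7-dimethyl-3,8-bis[(triethylsilyl)oxy]oct-4-ynal; 15 4-bromo-3-{[(tert-butyldimethylsilyl)oxy]methyl}furan-2(5H)-one
Product: 16 3-{[(tert-butyldimethylsilyl)oxy]methyl}-4-[(1S,3R,7S)-1,7-dihydroxy-3,7-dimethyl-3,8-bis[(triethylsilyl)oxy]oct-4-yn-1-yl]furan-2(5H)-one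
Conditions: CrCl2, chiral oxazoline–sulfonamide ligand N-[2-(4-isopropyl-4,5-dihydrooxazol-2-yl)-6-methylphenyl]methanesulfonamide (enantiomer matched to 8S), Et3N, NiCl2 (cat.), THF, rt
Reagents that add atoms: none
Why: Nozaki–Hiyama–Kishi reaction: zerovalent nickel inserts into the activated β-bromo enoate C–Br bond, transmetalation gives a vinylchromium species that adds only to the aldehyde (alkyne, lactone, silyl ethers and the tertiary alcohol are tolerated), and the chiral sulfonamide ligand on chromium selects the aldehyde face and sets C8 as S.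

Step 13
Reactants: 16 the (8S)-alcohol from step 12
Product: 17 (1S,3R,7S)-1-(4-{[(tert-butyldimethylsilyl)oxy]methyl}-5-oxo-2,5-dihydrofuran-3-yl)-7-hydroxy-3,7-dimethyl-3,8-bis[(triethylsilyl)oxy]oct-4-yn-1-yl methacrylate
Conditions: methacrylic anhydride, Et3N, DMAP (cat.), CH2Cl2, 0 °C to rt
Reagents that add atoms: methacrylic anhydride, CC(=C)C(=O)OC(=O)C(C)=C
Why: DMAP-catalysed acylation esterifies the secondary C8 alcohol with retention, while the tertiary C4 alcohol does not react under these conditions.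

Step 14
Reactants: 17 the C8 methacrylate with free C4–OH and C1≡C2 alkyne
Product: 18 (1S,3R)-1-(4-{[(tert-butyldimethylsilyl)oxy]methyl}-5-oxo-2,5-dihydrofuran-3-yl)-3-[(5S)-5-methyl-5-{[(triethylsilyl)oxy]methyl}-4,5-dihydrofuran-2-yl]-3-[(triethylsilyl)oxy]butyl methacrylate
Conditions: Ph3PAuNTf2 (5 mol %), 4 Å MS, toluene, rt; Et3N quench
Reagents that add atoms: none
Why: Gold-catalysed 5-endo-dig cycloisomerisation of a homopropargylic alcohol to a 2,3-dihydrofuran: the cationic gold complex activates C1≡C2, the C4 hydroxyl attacks C1 anti to gold (attack at C2 would be 4-exo) and protodeauration leaves H on C2; no stereocentre is made and C4 and C10 are untouched.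

Step 15
Reactants: 18 the dihydrofuran with C5–OSiEt3
Product: 19 (1S,3R)-1-(4-{[(tert-butyldimethylsilyl)oxy]methyl}-5-oxo-2,5-dihydrofuran-3-yl)-3-[(5S)-5-formyl-5-methyl-4,5-dihydrofuran-2-yl]-3-[(triethylsilyl)oxy]butyl methacrylate
Conditions: (COCl)2, DMSO, CH2Cl2, −78 to −30 °C; Et3N, to 0 °C
Reagents that add atoms: none
Why: Under Swern conditions a primary triethylsilyl ether is converted directly into the aldehyde while tert-butyldimethylsilyl and tertiary triethylsilyl ethers survive, and the medium is never acidic, so the enol ether is kept.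

Step 16
Reactants: 19 the C5 aldehyde
Product: 22 (4S,8S,10R)-13-[(tert-butyldimethylsilyl)oxy]-8-(methacryloyloxy)-10-[(triethylsilyl)oxy]-1,4-epoxygermacra-1,5,7(11)-trien-12,6-olide (C5=C6 cis in the ring), via silyloxyfuran aldehyde 20 (not isolated), via cyclised silyl aldolate 21 (not isolated)
Conditions: t-BuMe2SiOTf, i-Pr2NEt, CH2Cl2 (2 mM), −78 to 0 °C; then DBU, 0 °C to rt
Reagents that add atoms: none
Why: The silyl triflate and amine silylate the lactone carbonyl and remove a C6 proton to give the aromatic 2-silyloxyfuran 20, whose C6 adds to the silyl-triflate-activated C5 aldehyde (vinylogous Mukaiyama aldol) to give the silyl aldolate 21; DBU then removes the remaining acidic C6–H and expels the C5 silyloxide (E1cB) to form C5=C6. The closest known reaction type is the one-pot silyl triflate/amine then DBU vinylogous aldol condensation of α,β-disubstituted butenolides with aldehydes to γ-ylidenebutenolides, here run within one molecule at high dilution. The nine-membered ring is closed in a 9-(enolendo)-exo-trig mode (furan C6 onto the exocyclic C5=O), which also completes the ten-membered carbocycle. No new stereocentre survives, since the C5–O and C6–H centres of 21 are removed again; the alkene geometry is controlled by the ring, which holds C4 and C7 cis (the E descriptor of the target). The step needs C6 rather than C11 attack (C11 is fully substituted), enolisation of the lactone only (the aldehyde on quaternary C4 and the methacrylate have no α-hydrogen) and ring closure rather than oligomerisation (dilution). The C13 oxygen is kept as a silyl ether because an acetate there would be expelled from the oxyfuran.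

Step 17
Reactants: 22 the ring-closed bis-silyl ether
Product: 23 (4S,8S,10R)-10,13-dihydroxy-8-(methacryloyloxy)-1,4-epoxygermacra-1,5,7(11)-trien-12,6-olide
Conditions: Bu4NF, AcOH, THF, 0 °C to rt
Reagents that add atoms: none
Why: Fluoride cleaves the tertiary triethylsilyl and primary tert-butyldimethylsilyl ethers; buffering with acetic acid keeps the medium near neutral so that the enol lactone, the methacrylate and the enol ether are spared.

Step 18
Reactants: 23 the 10,13-diol
Product: 24 (4S,8S,10R)-13-acetoxy-10-hydroxy-8-(methacryloyloxy)-1,4-epoxygermacra-1,5,7(11)-trien-12,6-olide (target)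
Conditions: Ac2O, pyridine, DMAP (cat.), CH2Cl2, 0 °C
Reagents that add atoms: acetic anhydride, CC(=O)OC(C)=O
Why: Acetylation of the primary allylic C13 alcohol is fast, while the tertiary C10 alcohol next to the enol ether is not acylated under these conditions.

**Compound list**

1 | (E)-3-methylpent-2-en-4-yn-1-ol | C#C/C(C)=C/CO | starting material
2 | [(2S,3S)-3-ethynyl-3-methyloxiran-2-yl]methanol | C#C[C@]1(C)O[C@H]1CO | intermediate
3 | (R)-3-methylpent-4-yne-1,3-diol | C#C[C@](C)(O)CCO | intermediate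
4 | (R)-5-[(4-methoxybenzyl)oxy]-3-methylpent-1-yn-3-ol | C#C[C@](C)(O)CCOCc1ccc(OC)cc1 | intermediate
5 | (R)-triethyl({5-[(4-methoxybenzyl)oxy]-3-methylpent-1-yn-3-yl}oxy)silane | C#C[C@](C)(O[Si](CC)(CC)CC)CCOCc1ccc(OC)cc1 | intermediate
6 | (R)-2-methylglycidol | C[C@@]1(CO)CO1 | starting material
7 | triethylsilyl ether of (R)-2-methylglycidol | C[C@@]1(CO[Si](CC)(CC)CC)CO1 | intermediate
8 | lithium acetylide of 5 | [Li]C#C[C@](C)(O[Si](CC)(CC)CC)CCOCc1ccc(OC)cc1 | intermediate (not isolated)
9 | (2S,6R)-8-[(4-methoxybenzyl)oxy]-2,6-dimethyl-1,6-bis[(triethylsilyl)oxy]oct-4-yn-2-ol | CC[Si](CC)(CC)OC[C@@](C)(O)CC#C[C@](C)(O[Si](CC)(CC)CC)CCOCc1ccc(OC)cc1 | intermediate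
10 | (3R,7S)-3,7-dimethyl-3,8-bis[(triethylsilyl)oxy]oct-4-yne-1,7-diol | CC[Si](CC)(CC)OC[C@@](C)(O)CC#C[C@](C)(O[Si](CC)(CC)CC)CCO | intermediate
11 | (3R,7S)-7-hydroxy-3,7-dimethyl-3,8-bis[(triethylsilyl)oxy]oct-4-ynal | CC[Si](CC)(CC)OC[C@@](C)(O)CC#C[C@](C)(O[Si](CC)(CC)CC)CC=O | intermediate
12 | tetronic acid | O=C1COC(=O)C1 | starting material
13 | 4-bromo-2-oxo-2,5-dihydrofuran-3-carbaldehyde | O=CC1=C(Br)COC1=O | intermediate
14 | 4-bromo-3-(hydroxymethyl)furan-2(5H)-one | OCC1=C(Br)COC1=O | intermediate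
15 | 4-bromo-3-{[(tert-butyldimethylsilyl)oxy]methyl}furan-2(5H)-one | CC(C)(C)[Si](C)(C)OCC1=C(Br)COC1=O | intermediate
16 | 3-{[(tert-butyldimethylsilyl)oxy]methyl}-4-[(1S,3R,7S)-1,7-dihydroxy-3,7-dimethyl-3,8-bis[(triethylsilyl)oxy]oct-4-yn-1-yl]furan-2(5H)-one | CC[Si](CC)(CC)OC[C@@](C)(O)CC#C[C@](C)(O[Si](CC)(CC)CC)C[C@H](O)C1=C(CO[Si](C)(C)C(C)(C)C)C(=O)OC1 | intermediate
17 | C8 methacrylate of 16 | CC[Si](CC)(CC)OC[C@@](C)(O)CC#C[C@](C)(O[Si](CC)(CC)CC)C[C@H](OC(=O)C(C)=C)C1=C(CO[Si](C)(C)C(C)(C)C)C(=O)OC1 | intermediate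
18 | dihydrofuran from 17 (C5–OSiEt3) | CC[Si](CC)(CC)OC[C@]1(C)CC=C(O1)[C@](C)(O[Si](CC)(CC)CC)C[C@H](OC(=O)C(C)=C)C2=C(CO[Si](C)(C)C(C)(C)C)C(=O)OC2 | intermediate
19 | C5 aldehyde from 18 | O=C[C@]1(C)CC=C(O1)[C@](C)(O[Si](CC)(CC)CC)C[C@H](OC(=O)C(C)=C)C2=C(CO[Si](C)(C)C(C)(C)C)C(=O)OC2 | intermediate
20 | 2-silyloxyfuran of 19 | O=C[C@]1(C)CC=C(O1)[C@](C)(O[Si](CC)(CC)CC)C[C@H](OC(=O)C(C)=C)c2coc(O[Si](C)(C)C(C)(C)C)c2CO[Si](C)(C)C(C)(C)C | intermediate (not isolated)
21 | cyclised C5 silyl aldolate (C5/C6 epimers) | CC(=C)C(=O)O[C@H]1C[C@@](C)(O[Si](CC)(CC)CC)C2=CC[C@@](C)(C(O[Si](C)(C)C(C)(C)C)C3OC(=O)C(CO[Si](C)(C)C(C)(C)C)=C31)O2 | intermediate (not isolated)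
22 | (4S,8S,10R)-13-O-TBS, 10-O-TES ring-closed trienolide | CC(=C)C(=O)O[C@H]1C[C@@](C)(O[Si](CC)(CC)CC)C2=CC[C@@](C)(/C=C3/OC(=O)C(CO[Si](C)(C)C(C)(C)C)=C31)O2 | intermediate
23 | (4S,8S,10R)-10,13-diol | CC(=C)C(=O)O[C@H]1C[C@@](C)(O)C2=CC[C@@](C)(/C=C3/OC(=O)C(CO)=C31)O2 | intermediate
24 | CNP0394509.2 | C=C(C)C(=O)O[C@H]1C[C@@](C)(O)C2=CC[C@@](C)(/C=C3/OC(=O)C(COC(C)=O)=C31)O2 | target

**Count and risks**

Total steps: 18. Longest linear sequence: 14 steps (1–4, 6–8, 12–18).

Risk 1, step 16. The tethered silyloxyfuran may be consumed by intermolecular aldol addition (oligomers) before the nine-membered transition state is reached, or the silyl triflate may ionise the allylic C8 or C13 oxygens of the electron-rich furan. The fallback sets out from 15 and returns at 22, and replaces the reversible aldol by an irreversible phosphonate olefination at the same bond. Radical bromination of 15 at C6 (NBS, AIBN, PhCF3, 80 °C) gives the 4,5-dibromofuranone F1. Arbuzov reaction with P(OEt)3 (toluene, 60 °C) at the reactive γ-bromide gives the γ-phosphonate F2. F2 takes the place of 15 in the Ni/Cr union with 11 to give the alcohol F3, which is carried through the same acylation (methacrylic anhydride, pyridine, DMAP) to the methacrylate F4, the gold cycloisomerisation to the dihydrofuran F5 and the Swern oxidation to the aldehyde F6. LiCl and DBU in MeCN at high dilution (Masamune–Roush Horner–Wadsworth–Emmons conditions) then close C5=C6 and give 22.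

Risk 2, step 12. Facial selectivity in the addition of the vinylchromium to the aldehyde may be poor, because the β-carbon is quaternary and gives no substrate bias, or the ligand and substrate may be mismatched. The fallback sets out from 11 and 15 and returns at 17, and sets C8 by inversion instead of by addition. The union is run with the ligand enantiomer that gives the (8R)-alcohol F7 (or without ligand, followed by separation). Mitsunobu esterification of F7 with methacrylic acid (PPh3, DIAD, toluene, 0 °C) gives 17 with inversion; any (8S)-alcohol 16 is acylated as in step 13, so both epimers converge.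

Risk 3, step 9. The doubly electrophilic bromo aldehyde may polymerise or hydrolyse during formation and work-up, and the following 1,2-reduction may lose the bromide. The fallback sets out from 11 and returns at 16, and introduces C13 after the fragment union. Purchased 3,4-dibromofuran-2(5H)-one replaces 15 in the Ni/Cr step, where insertion occurs at the β C–Br bond (the vinylogous acyl bromide), to give the α-bromobutenolide alcohol F8. Stille coupling with (tributylstannyl)methanol (Pd(PPh3)4, dioxane, 90 °C) gives the diol F9. Selective silylation of the primary allylic hydroxyl (t-BuMe2SiCl, imidazole, CH2Cl2, 0 °C) gives 16.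

**Further compounds**

F1 | step 16 | 4,5-dibromo-3-{[(tert-butyldimethylsilyl)oxy]methyl}furan-2(5H)-one (racemic) | CC(C)(C)[Si](C)(C)OCC1=C(Br)C(Br)OC1=O
F2 | step 16 | diethyl (3-bromo-4-{[(tert-butyldimethylsilyl)oxy]methyl}-5-oxo-2,5-dihydrofuran-2-yl)phosphonate | CCOP(=O)(OCC)C1OC(=O)C(CO[Si](C)(C)C(C)(C)C)=C1Br
F3 | step 16 | C6-diethylphosphonate analogue of alcohol 16 (C6 epimers) | CC[Si](CC)(CC)OC[C@@](C)(O)CC#C[C@](C)(O[Si](CC)(CC)CC)C[C@H](O)C1=C(CO[Si](C)(C)C(C)(C)C)C(=O)OC1P(=O)(OCC)OCC
F4 | step 16 | C6-diethylphosphonate analogue of methacrylate 17 | CC[Si](CC)(CC)OC[C@@](C)(O)CC#C[C@](C)(O[Si](CC)(CC)CC)C[C@H](OC(=O)C(C)=C)C1=C(CO[Si](C)(C)C(C)(C)C)C(=O)OC1P(=O)(OCC)OCC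
F5 | step 16 | C6-diethylphosphonate analogue of dihydrofuran 18 | CC[Si](CC)(CC)OC[C@]1(C)CC=C(O1)[C@](C)(O[Si](CC)(CC)CC)C[C@H](OC(=O)C(C)=C)C2=C(CO[Si](C)(C)C(C)(C)C)C(=O)OC2P(=O)(OCC)OCC
F6 | step 16 | C6-diethylphosphonate analogue of aldehyde 19 | O=C[C@]1(C)CC=C(O1)[C@](C)(O[Si](CC)(CC)CC)C[C@H](OC(=O)C(C)=C)C2=C(CO[Si](C)(C)C(C)(C)C)C(=O)OC2P(=O)(OCC)OCC
F7 | step 12 | (8R)-epimer of alcohol 16 | CC[Si](CC)(CC)OC[C@@](C)(O)CC#C[C@](C)(O[Si](CC)(CC)CC)C[C@@H](O)C1=C(CO[Si](C)(C)C(C)(C)C)C(=O)OC1
F8 | step 9 | 3-bromo-4-[(1S,3R,7S)-1,7-dihydroxy-3,7-dimethyl-3,8-bis[(triethylsilyl)oxy]oct-4-yn-1-yl]furan-2(5H)-one | CC[Si](CC)(CC)OC[C@@](C)(O)CC#C[C@](C)(O[Si](CC)(CC)CC)C[C@H](O)C1=C(Br)C(=O)OC1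
F9 | step 9 | 4-[(1S,3R,7S)-1,7-dihydroxy-3,7-dimethyl-3,8-bis[(triethylsilyl)oxy]oct-4-yn-1-yl]-3-(hydroxymethyl)furan-2(5H)-one | CC[Si](CC)(CC)OC[C@@](C)(O)CC#C[C@](C)(O[Si](CC)(CC)CC)C[C@H](O)C1=C(CO)C(=O)OC1
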